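**Retrosynthetic overview**

1. The four aldehydes are unveiled last by periodate cleavage of two cis-cyclopentane-1,2-diols. Both identical acyl groups come from one acid, 23, made from a ribose-derived cyclopentenone whose ring is sacrificial and encodes the (S)-centre and the enal.
2. The core is diol 16, in which O1 and O11 (the two oxygens that stay free) are tied in a temporary trans-fused pyran ring. Because C1 and C11 are 1,5-related through C9–C5–C4, this ring leaves only O3 and O7 for acylation and fixes C4 by the equatorial preference of the free arm.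
3. The cyclopentane, the only ring of the target, is made by a (3+2) union of (E)-pent-3-en-2-one (C7–C8 with C10; the acetyl group is a latent O7) with the 2-alkylidenecyclopropanecarboxylate 6 (C9–C5–C6 with C1, C4, C3, C11). This forms C6–C7 and C8–C9.
4. Enabling feature: C9 carries a carboxyl-level carbon (C1) and C5 carries the branch carbon C4, so C9–C5(=C4)–C6 is a trimethylenemethane. Closing the non-target bond C6–C9 stores it as a strained cyclopropane that palladium can open, and the all-trans pattern on C5/C9/C8/C7 lets the enolisable centres C7 and C9 settle thermodynamically.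
5. Ring order: sacrificial cyclopropane (steps 2–4), cyclopentane (step 5), lactone then methyl pyranoside (steps 10–12, opened in step 19); the ribose-derived cyclopentanes are cleaved in step 20.

Key step: step 5

Remark on locants: the core is numbered as an iridane. Ring C5–C6–C7–C8–C9; C10 is the methyl on C8; C1 is the hydroxymethyl carbon on C9; C4 is the branch carbon on C5 and carries C3 (acylated arm) and C11 (free arm). With the ring drawn so that C5→C6→C7→C8→C9 runs counterclockwise, the target has the C4 branch up, O7 down, C10 up and C1 down.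

Assumption: the ribose-derived enone 17 is taken as a purchased material. Lactols 15 and 25 are anomeric mixtures of no consequence and are left unassigned at the anomeric carbon; acetals 16 and 24 are drawn as the axial methyl glycoside.

**Route**

Step 1
Reactants: 1 2-methylenepropane-1,3-diol
Product: 2 2,2-dimethyl-5-methylene-1,3-dioxane
Conditions: 2,2-dimethoxypropane, PPTS (cat.), CH2Cl2, rt
Reagents that add atoms: 2,2-dimethoxypropane COC(C)(C)OC
Why: Acid-catalysed transketalisation of a 1,3-diol is driven by loss of methanol and creates no stereocentre.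

Step 2
Reactants: 2 2,2-dimethyl-5-methylene-1,3-dioxane
Product: 3 1,1-dibromo-6,6-dimethyl-5,7-dioxaspiro[2.5]octane
Conditions: CHBr3, 50% aq. NaOH, BnEt3NCl (cat.), CH2Cl2, 0 °C to rt
Reagents that add atoms: bromoform BrC(Br)Br
Why: Phase-transfer dibromocyclopropanation, in which dibromocarbene adds to the 1,1-disubstituted alkene; the carbene carbon becomes C5 and no stereocentre is formed.

Step 3
Reactants: 3 1,1-dibromo-6,6-dimethyl-5,7-dioxaspiro[2.5]octane
Product: 4 5-ethenylidene-2,2-dimethyl-1,3-dioxane (1,1-disubstituted allene)
Conditions: MeLi, Et2O, −78 to −30 °C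
Reagents that add atoms: none
Why: Doering–Moore–Skattebøl allene synthesis, in which bromine–lithium exchange gives a cyclopropylidene carbenoid that opens to the allene; no stereocentre is formed.

Step 4
Reactants: 4 5-ethenylidene-2,2-dimethyl-1,3-dioxane, 5 ethyl diazoacetate
Product: 6 ethyl 2-(2,2-dimethyl-1,3-dioxan-5-ylidene)cyclopropane-1-carboxylate (racemate)
Conditions: Rh2(OAc)4 (0.5 mol%), CH2Cl2, rt, slow addition of the diazo ester to a threefold excess of the allene
Reagents that add atoms: none
Why: Rhodium-carbenoid cyclopropanation should take place at the unhindered terminal C=CH2 bond of the allene (the other π-bond is fully substituted and deactivated by two allylic C–O bonds); the racemic stereocentre is of no consequence because it becomes planar in step 5.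

Step 5
Reactants: 6 ethyl 2-(2,2-dimethyl-1,3-dioxan-5-ylidene)cyclopropane-1-carboxylate, 7 (E)-pent-3-en-2-one
Product: 8 ethyl 3-acetyl-5-(2,2-dimethyl-1,3-dioxan-5-ylidene)-2-methylcyclopentane-1-carboxylate (C7 acetyl down, C8 methyl up, both C9 epimers)
Conditions: Pd2(dba)3·CHCl3 (2.5 mol%), (S)-BINOL-derived phosphoramidite of (R,R)-bis(1-phenylethyl)amine (10 mol%), PhMe, 60 °C, enone in threefold excess
Reagents that add atoms: none
Why: Proposed new method: oxidative addition of zerovalent palladium into the distal C6–C9 σ-bond of 6 (both ends allylic, about 40 kcal/mol of ring strain released, heterolysis assisted by the ester on C9) should give an ester-stabilised trimethylenemethane–palladium zwitterion, with the π-allyl over C6–C5–C4 and the enolate at C9. The closest known reactions are the palladium-catalysed (3+2) codimerisation of methylenecyclopropanes with electron-poor alkenes through distal-bond cleavage and the enantioselective trimethylenemethane cycloaddition of acceptor-substituted silyl acetate donors with phosphoramidite ligands; what is new is generating the acceptor-substituted species from a cyclopropane under a chiral ligand. The enolate carbon C9 adds in Michael fashion to C8 of the enone (bond C8–C9), and the resulting ketone enolate closes the only new ring by intramolecular Tsuji–Trost alkylation at the unsubstituted allyl terminus C6 (bond C6–C7; 5-exo-tet with respect to the palladium-bearing terminus, the central allyl carbon C5 lying in the ring and the exocyclic C5=C4 alkene being retained), which returns zerovalent palladium. C8 is set in the Michael step by the chiral ligand (the ligand antipode is taken if the sense proves opposite), C7 is set in the ring closure trans to the C8 methyl (also the thermodynamic arrangement), and C9 is not controlled and is erased in step 6. The step needs distal rather than proximal cleavage and C9 rather than C4 as the nucleophile, both secured by the ester on C9, and closure at C6 rather than C4, secured by a CH2 terminus competing with a fully substituted terminus flanked by two CH2O groups.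

Step 6
Reactants: 8 (3+2) adduct
Product: 9 ethyl 4-acetyl-2-(2,2-dimethyl-1,3-dioxan-5-yl)-5-methylcyclopent-1-ene-1-carboxylate (C7 acetyl and C8 methyl trans)
Conditions: DBU (0.2 equiv), CH2Cl2, rt
Reagents that add atoms: none
Why: Base-mediated prototropic shift through the ester dienolate moves the exocyclic alkene into conjugation (C9=C5), which removes the uncontrolled C9 centre; C8 is not acidic and C7 stays in its favoured trans arrangement.

Step 7
Reactants: 9 conjugated enoate
Product: 10 ethyl 3-acetyl-5-(2,2-dimethyl-1,3-dioxan-5-yl)-2-methylcyclopentane-1-carboxylate (C5 branch, C8 methyl and C9 ester up; C7 acetyl down)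
Conditions: H2 (20 bar), [Ir(cod)(PCy3)(py)]PF6 (5 mol%), CH2Cl2, rt
Reagents that add atoms: none
Why: Carbonyl-directed homogeneous hydrogenation, in which the cationic iridium catalyst is anchored by the C7 acetyl oxygen on the lower face (also the face remote from the allylic C8 methyl) and delivers both hydrogens syn, setting C5 with the branch cis to the C8 methyl and, provisionally, C9.

Step 8
Reactants: 10 keto ester
Product: 11 ethyl 3-acetyl-5-(2,2-dimethyl-1,3-dioxan-5-yl)-2-methylcyclopentane-1-carboxylate, all-trans (C9 ester down)
Conditions: NaOEt (0.3 equiv), EtOH, 40 °C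
Reagents that add atoms: none
Why: Thermodynamic epimerisation through the ester enolate places the C9 ester trans to both neighbours, while the ketone-adjacent C7 is already in its favoured configuration.

Step 9
Reactants: 11 all-trans keto ester
Product: 12 ethyl 3-acetoxy-5-(2,2-dimethyl-1,3-dioxan-5-yl)-2-methylcyclopentane-1-carboxylate, all-trans
Conditions: mCPBA, NaHCO3, CH2Cl2, rt
Reagents that add atoms: mCPBA OOC(=O)c1cccc(Cl)c1
Why: Baeyer–Villiger oxidation, in which the secondary ring carbon C7 migrates in preference to methyl with retention, so the acetyl group becomes the C7 acetate with oxygen trans to the C8 methyl.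

Step 10
Reactants: 12 all-trans acetate
Product: 14 trans-fused δ-lactone (C1 carbonyl joined to O11, free C3 hydroxymethyl equatorial, O7 acetate), via diol ester 13 (not isolated)
Conditions: TsOH·H2O (10 mol%), MeCN–H2O, rt; then PhMe, 80 °C
Reagents that add atoms: none
Why: Acetonide hydrolysis followed by acid-catalysed lactonisation of the C1 ester with one of the two diastereotopic hydroxymethyl arms should, after equilibration by translactonisation, favour the trans-fused lactone whose free CH2OH is equatorial, which is the C4 configuration of the target; the acetate on O7 prevents a bridged lactone.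

Step 11
Reactants: 14 trans-fused δ-lactone
Product: 15 lactol triol (C1 lactol joined to O11; C3 and C7 hydroxyls free)
Conditions: i-Bu2AlH (5 equiv), CH2Cl2, −78 °C; MeOH, then aq. potassium sodium tartrate
Reagents that add atoms: none
Why: Hydride reduction at low temperature stops at the lactol (stable aluminium hemiacetal) and also cleaves the acetate reductively; the only new centre is the anomeric one, which is of no consequence.

Step 12
Reactants: 15 lactol triol
Product: 16 methyl acetal diol (trans-fused 1-methoxy pyran; C3 and C7 hydroxyls free)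
Conditions: MeOH, CSA (5 mol%), 40 °C
Reagents that add atoms: methanol CO
Why: Fischer-type glycosidation under equilibrating conditions gives the methyl pyranoside and lets the two hydroxymethyl arms exchange through the ring-opened oxocarbenium ion, so the trans-fused chair with equatorial CH2OH and axial methoxy, which has the required C4 configuration, should predominate.

Step 13
Reactants: 17 (3aR,6aR)-2,2-dimethyl-3a,6a-dihydro-4H-cyclopenta[d][1,3]dioxol-4-one
Product: 18 (3aR,6aR)-2,2-dimethyltetrahydro-4H-cyclopenta[d][1,3]dioxol-4-one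
Conditions: H2 (1 atm), Pd/C (10% palladium on carbon), EtOAc, rt
Reagents that add atoms: none
Why: Heterogeneous hydrogenation of the enone C=C bond leaves the two acetonide stereocentres untouched.

Step 14
Reactants: 18 saturated ketone
Product: 20 methyl 2-[(3aR,5S,6aR)-2,2-dimethyl-4-oxotetrahydro-4H-cyclopenta[d][1,3]dioxol-5-yl]acetate, via lithium enolate 19 (not isolated)
Conditions: lithium diisopropylamide, THF, −78 °C; then BrCH2CO2Me, DMPU, −78 to −30 °C
Reagents that add atoms: methyl bromoacetate COC(=O)CBr
Why: Kinetic enolate alkylation, in which deprotonation occurs on the CH2 side and the electrophile enters on the convex face of the cis-fused bicycle, trans to the dioxolane, setting the future (S)-centre of the acyl group.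

Step 15
Reactants: 20 alkylated ketone
Product: 21 methyl 2-[(3aS,4E,5S,6aR)-4-ethylidene-2,2-dimethyltetrahydro-4H-cyclopenta[d][1,3]dioxol-5-yl]acetate
Conditions: EtPPh3Br, KOt-Bu, THF, 0 °C to rt
Reagents that add atoms: ethyltriphenylphosphonium bromide CC[P+](c1ccccc1)(c1ccccc1)c1ccccc1.[Br-]
Why: Wittig olefination with the non-stabilised ylide, whose methyl group is expected to point away from the dioxolane oxygen and so give the geometry that maps onto the (E)-enal; a minor geometric isomer would be separated here.

Step 16
Reactants: 21 ethylidene ester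
Product: 23 2-[(3aS,4E,5S,6aR)-4-ethylidene-2,2-dimethyltetrahydro-4H-cyclopenta[d][1,3]dioxol-5-yl]acetic acid, via lithium carboxylate 22 (not isolated)
Conditions: LiOH·H2O, THF–H2O, rt; then 1 M HCl to pH 4, 0 °C
Reagents that add atoms: lithium hydroxide [Li+].[OH-]
Why: Saponification; the stereocentre is β to the carboxyl group and cannot epimerise, and the acetonide survives a brief cold acidification.

Step 17
Reactants: 16 methyl acetal diol, 23 acid (2.5 equiv)
Product: 24 bis-ester (O3 and O7 acylated by 23; O1 and O11 in the methyl acetal ring)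
Conditions: EDCI·HCl, DMAP, CH2Cl2, rt
Reagents that add atoms: none
Why: Steglich esterification acylates the primary C3 hydroxyl and the secondary C7 hydroxyl with the same acid, with retention at C7, while O1 and O11 are locked in the acetal ring.

Step 18
Reactants: 24 bis-ester
Product: 25 lactol bis-ester with two free cis-cyclopentane-1,2-diols
Conditions: 2 M aq. HCl–THF (1:3), rt
Reagents that add atoms: water O
Why: Aqueous acid hydrolysis cleaves the methyl acetal and both acetonides in one operation, leaves the esters intact and keeps O11 in the lactol ring so that the C3 acyl group cannot migrate.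

Step 19
Reactants: 25 lactol bis-ester
Product: 26 hexaol bis-ester (C1 and C11 primary alcohols free; two cis-diols)
Conditions: NaBH4, THF–pH 7 phosphate buffer, 0 °C; AcOH quench
Reagents that add atoms: none
Why: Chemoselective borohydride reduction of the lactol through its open hydroxy aldehyde releases the C1 and C11 alcohols without reducing the esters; cold buffered conditions leave little time for 1,3-acyl migration.

Step 20
Reactants: 26 hexaol bis-ester
Product: 27 CNP0192766.1
Conditions: NaIO4, THF–H2O (pH 7), 0 °C to rt
Reagents that add atoms: none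
Why: Periodate glycol cleavage of both cis-cyclopentane-1,2-diols unveils the four aldehydes under neutral conditions; the acyl stereocentres are untouched and each ethylidene becomes the (E)-2-formylbut-2-enyl unit.

**Compound list**

1 | 2-methylenepropane-1,3-diol | C=C(CO)CO | starting material
2 | 2,2-dimethyl-5-methylene-1,3-dioxane | C=C1COC(C)(C)OC1 | intermediate
3 | 1,1-dibromo-6,6-dimethyl-5,7-dioxaspiro[2.5]octane | CC1(C)OCC2(CO1)CC2(Br)Br | intermediate
4 | 5-ethenylidene-2,2-dimethyl-1,3-dioxane | C=C=C1COC(C)(C)OC1 | intermediate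
5 | ethyl diazoacetate | CCOC(=O)C=[N+]=[N-] | starting material
6 | ethyl 2-(2,2-dimethyl-1,3-dioxan-5-ylidene)cyclopropane-1-carboxylate (racemate) | CCOC(=O)C1CC1=C2COC(C)(C)OC2 | intermediate
7 | (E)-pent-3-en-2-one | C/C=C/C(C)=O | starting material
8 | ethyl 3-acetyl-5-(2,2-dimethyl-1,3-dioxan-5-ylidene)-2-methylcyclopentane-1-carboxylate (acetyl/methyl trans; C9 epimers) | CCOC(=O)C1C(=C2COC(C)(C)OC2)C[C@@H](C(C)=O)[C@@H]1C | intermediate
9 | ethyl 4-acetyl-2-(2,2-dimethyl-1,3-dioxan-5-yl)-5-methylcyclopent-1-ene-1-carboxylate (acetyl/methyl trans) | CCOC(=O)C1=C(C2COC(C)(C)OC2)C[C@@H](C(C)=O)[C@@H]1C | intermediate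
10 | ethyl 3-acetyl-5-(2,2-dimethyl-1,3-dioxan-5-yl)-2-methylcyclopentane-1-carboxylate (C5 branch, C8 methyl, C9 ester cis; C7 acetyl trans to them) | CC1(C)OCC(CO1)[C@@H]2C[C@@H](C(C)=O)[C@H](C)[C@@H]2C(=O)OCC | intermediate
11 | C9 epimer of 10, all-trans keto ester | CC1(C)OCC(CO1)[C@@H]2C[C@@H](C(C)=O)[C@H](C)[C@H]2C(=O)OCC | intermediate
12 | ethyl 3-acetoxy-5-(2,2-dimethyl-1,3-dioxan-5-yl)-2-methylcyclopentane-1-carboxylate, all-trans | CC1(C)OCC(CO1)[C@@H]2C[C@@H](OC(C)=O)[C@H](C)[C@H]2C(=O)OCC | intermediate
13 | ethyl 3-acetoxy-5-(1,3-dihydroxypropan-2-yl)-2-methylcyclopentane-1-carboxylate, all-trans | OCC(CO)[C@@H]1C[C@@H](OC(C)=O)[C@H](C)[C@H]1C(=O)OCC | intermediate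
14 | trans-fused δ-lactone (C1 carbonyl to O11; equatorial C3 hydroxymethyl; O7 acetate) | OC[C@H](CO2)[C@@H]1C[C@@H](OC(C)=O)[C@H](C)[C@H]1C2=O | intermediate
15 | lactol triol (anomers) | OC[C@H](CO2)[C@@H]1C[C@@H](O)[C@H](C)[C@H]1C2O | intermediate
16 | methyl acetal diol (axial methoxy) | OC[C@H](CO2)[C@@H]1C[C@@H](O)[C@H](C)[C@H]1[C@H]2OC | intermediate
17 | (3aR,6aR)-2,2-dimethyl-3a,6a-dihydro-4H-cyclopenta[d][1,3]dioxol-4-one | O=C1C=C[C@H]2OC(C)(C)O[C@@H]12 | starting material
18 | (3aR,6aR)-2,2-dimethyltetrahydro-4H-cyclopenta[d][1,3]dioxol-4-one | O=C1CC[C@H]2OC(C)(C)O[C@@H]12 | intermediate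
19 | lithium enolate of 18 (CH2 side) | [Li+].[O-]C1=CC[C@H]2OC(C)(C)O[C@@H]12 | intermediate
20 | methyl 2-[(3aR,5S,6aR)-2,2-dimethyl-4-oxotetrahydro-4H-cyclopenta[d][1,3]dioxol-5-yl]acetate | COC(=O)C[C@@H]1C[C@H]2OC(C)(C)O[C@H]2C1=O | intermediate
21 | methyl 2-[(3aS,4E,5S,6aR)-4-ethylidene-2,2-dimethyltetrahydro-4H-cyclopenta[d][1,3]dioxol-5-yl]acetate | COC(=O)C[C@@H]1C[C@H]2OC(C)(C)O[C@H]2/C1=C/C | intermediate
22 | lithium carboxylate of 23 | [Li+].[O-]C(=O)C[C@@H]1C[C@H]2OC(C)(C)O[C@H]2/C1=C/C | intermediate
23 | 2-[(3aS,4E,5S,6aR)-4-ethylidene-2,2-dimethyltetrahydro-4H-cyclopenta[d][1,3]dioxol-5-yl]acetic acid | OC(=O)C[C@@H]1C[C@H]2OC(C)(C)O[C@H]2/C1=C/C | intermediate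
24 | bis-ester of 16 with 23 at O3 and O7 | C(OC(=O)C[C@@H]1C[C@H]2OC(C)(C)O[C@H]2/C1=C/C)[C@H](CO3)[C@@H]1C[C@@H](OC(=O)C[C@@H]2C[C@H]4OC(C)(C)O[C@H]4/C2=C/C)[C@H](C)[C@H]1[C@H]3OC | intermediate
25 | lactol bis-ester with two free cis-diols (anomers) | C(OC(=O)C[C@@H]1C[C@@H](O)[C@@H](O)/C1=C/C)[C@H](CO3)[C@@H]1C[C@@H](OC(=O)C[C@@H]2C[C@@H](O)[C@@H](O)/C2=C/C)[C@H](C)[C@H]1C3O | intermediate
26 | hexaol bis-ester | C(OC(=O)C[C@@H]1C[C@@H](O)[C@@H](O)/C1=C/C)[C@H](CO)[C@@H]1C[C@@H](OC(=O)C[C@@H]2C[C@@H](O)[C@@H](O)/C2=C/C)[C@H](C)[C@H]1CO | intermediate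
27 | CNP0192766.1 | C/C=C(/C=O)[C@@H](CC=O)CC(=O)OC[C@H](CO)[C@@H]1C[C@@H](OC(=O)C[C@H](CC=O)/C(C=O)=C\C)[C@H](C)[C@H]1CO | target

**Step count and risks**

Total step count: 20. Longest linear sequence: 16 steps (steps 1–12 and 17–20, from 1).

Steps most likely to fail:

1. Step 5 (proposed new method). The chiral ligand may slow or stop oxidative addition into the fully substituted alkylidenecyclopropane, ring closure may occur at the wrong allyl terminus, or asymmetric induction may be poor. Fallback with known chemistry, setting out from 6: the cycloaddition is run under the classical achiral conditions for methylenecyclopropane–alkene codimerisation (Pd2(dba)3·CHCl3, P(O-i-Pr)3, PhMe, 100 °C). This gives 8 as a racemate, that is, together with its mirror image ent-8 F1. Steps 6–9 are run on the racemate, which carries ent-9 F2, ent-10 F3, ent-11 F4 and ent-12 F5 alongside 9–12. Racemic 12 is then resolved by lipase-catalysed hydrolysis (Candida antarctica lipase B, pH 7 phosphate buffer/MTBE, rt). By the usual empirical rule for lipases and secondary alcohols, the (R)-configured acetate 12 should react faster and give the hydroxy ester F6, leaving F5. F6 is separated and re-acetylated (Ac2O, pyridine, DMAP), and the route is rejoined at 12.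

2. Step 7. Reduction of the tetrasubstituted enoate may be incomplete, or hydrogen may be delivered from the wrong face if ketone coordination is too weak. Fallback setting out from 9: the ketone is reduced (NaBH4, CeCl3·7H2O, MeOH, −20 °C) to the carbinol F7 (epimers at the carbinol carbon, of no consequence). Its hydroxyl, a much stronger directing group, steers hydrogenation with [Rh(nbd)(dppb)]BF4 (H2, CH2Cl2) to the lower face and gives the saturated hydroxy ester F8. Dess–Martin oxidation then returns 10.

3. Step 12. Thermodynamic discrimination between the two hydroxymethyl arms may be insufficient during lactol and acetal equilibration, which would erode the C4 configuration. Fallback setting out from 14 (the major lactone is purified; the minor C4-epimeric lactone is recycled with TsOH in PhMe): the free arm is locked as the silyl ether F9 (TBDPSCl, imidazole, DMF). Reduction with i-Bu2AlH at −78 °C gives the lactol F10, in which the blocked C3 arm can no longer exchange with O11. CSA/MeOH gives the methyl acetal F11, and TBAF (THF, AcOH buffer) returns 16.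

**Further compounds**

F1 | step 5 | ent-8, mirror image of the (3+2) adduct | CCOC(=O)C1C(=C2COC(C)(C)OC2)C[C@H](C(C)=O)[C@H]1C
F2 | step 5 | ent-9 | CCOC(=O)C1=C(C2COC(C)(C)OC2)C[C@H](C(C)=O)[C@H]1C
F3 | step 5 | ent-10 | CC1(C)OCC(CO1)[C@H]2C[C@H](C(C)=O)[C@@H](C)[C@H]2C(=O)OCC
F4 | step 5 | ent-11 | CC1(C)OCC(CO1)[C@H]2C[C@H](C(C)=O)[C@@H](C)[C@@H]2C(=O)OCC
F5 | step 5 | ent-12 | CC1(C)OCC(CO1)[C@H]2C[C@H](OC(C)=O)[C@@H](C)[C@@H]2C(=O)OCC
F6 | step 5 | ethyl 5-(2,2-dimethyl-1,3-dioxan-5-yl)-3-hydroxy-2-methylcyclopentane-1-carboxylate, all-trans | CC1(C)OCC(CO1)[C@@H]2C[C@@H](O)[C@H](C)[C@H]2C(=O)OCC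
F7 | step 7 | ethyl 2-(2,2-dimethyl-1,3-dioxan-5-yl)-4-(1-hydroxyethyl)-5-methylcyclopent-1-ene-1-carboxylate | CCOC(=O)C1=C(C2COC(C)(C)OC2)C[C@@H](C(C)O)[C@@H]1C
F8 | step 7 | ethyl 5-(2,2-dimethyl-1,3-dioxan-5-yl)-3-(1-hydroxyethyl)-2-methylcyclopentane-1-carboxylate (ring stereochemistry as in 10) | CC1(C)OCC(CO1)[C@@H]2C[C@@H](C(C)O)[C@H](C)[C@@H]2C(=O)OCC
F9 | step 12 | O3-TBDPS ether of lactone 14 | CC(C)(C)[Si](c1ccccc1)(c1ccccc1)OC[C@H](CO2)[C@@H]1C[C@@H](OC(C)=O)[C@H](C)[C@H]1C2=O
F10 | step 12 | O3-TBDPS lactol (anomers) | CC(C)(C)[Si](c1ccccc1)(c1ccccc1)OC[C@H](CO2)[C@@H]1C[C@@H](O)[C@H](C)[C@H]1C2O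
F11 | step 12 | O3-TBDPS methyl acetal | CC(C)(C)[Si](c1ccccc1)(c1ccccc1)OC[C@H](CO2)[C@@H]1C[C@@H](O)[C@H](C)[C@H]1[C@H]2OC
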